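**Retrosynthetic overview**
1. The target is traced back to the 10-ketone 22, the 6α-alcohol 18 and the dienone 15; the C10 ketone is the handle for all seven-ring functionality (C8 methyl by conjugate addition, C7=C8 and C6–O by dienone, α-epoxide and reductive opening).
2. The 3β,4β-diol comes from cyclopentene 10 by dihydroxylation on the convex face; 10 comes from the 3α-alcohol 9 by syn-dehydration.
3. Key disconnection C2–C3: bicyclic 9 comes from monocyclic aldehyde 8 by a Prins cyclization ended by a pinacol shift, which closes the five-membered ring and turns the cyclohexane into the cycloheptanone in one operation.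
4. The enabling feature is the array O–C3–C2H2–C1(CH3, quaternary ring fusion)–C10–O: a methylene between an oxygenated carbon and a quaternary carbon that carries an oxygenated neighbour in the seven-membered ring.
5. Aldehyde 8 comes from cyclohexanone and a nitroalkene (one catalytic asymmetric Michael addition sets the absolute configuration), isopropenyl addition and a Nef reaction; ring order: six-membered ring (bought), then five- and seven-membered rings together in the key step.

Key step: step 6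

Remark: bicyclic compounds carry daucane locants (C1 ring-fusion carbon with methyl, C2, C3, C4 isopropyl carbon, C5 ring-fusion CH, C6 to C10 round the seven-membered ring back to C1); β is the face of the 1-methyl group and of H-5, and the ring fusion is cis throughout.

**Route**

Step 1
Reactants: 1 2-methylpropanal
Product: 3 (E)-3-methyl-1-nitrobut-1-ene, via 3-methyl-1-nitrobutan-2-ol 2 (not isolated)
Conditions: MeNO2, KOtBu (cat.), THF/t-BuOH, 0 °C; then (CF3CO)2O, Et3N, CH2Cl2, −10 °C
Reagents that add atoms: nitromethane C[N+](=O)[O-]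
Why: Henry addition followed by dehydration of the nitro alcohol through its trifluoroacetate should give the conjugated nitroalkene as the favoured E isomer.

Step 2
Reactants: 4 cyclohexanone; 3 (E)-3-methyl-1-nitrobut-1-ene
Product: 5 (2R)-2-[(2R)-3-methyl-1-nitrobutan-2-yl]cyclohexan-1-one
Conditions: (R)-1-(pyrrolidin-2-ylmethyl)pyrrolidine (15 mol %), CF3CO2H (15 mol %), cyclohexanone (5 equiv), 0 °C to rt
Reagents that add atoms: none
Why: Enamine-catalysed Michael addition through an acyclic synclinal transition state should give the syn adduct, the (R)-pyrrolidine shielding one enamine face so that both new centres are R (mirror image of the usual result with L-proline-derived amines).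

Step 3
Reactants: 5 (2R)-2-[(2R)-3-methyl-1-nitrobutan-2-yl]cyclohexan-1-one
Product: 6 (1R,2R)-2-[(2R)-3-methyl-1-nitrobutan-2-yl]-1-(prop-1-en-2-yl)cyclohexan-1-ol
Conditions: CH2=C(CH3)MgBr (3 equiv), CeCl3 (3 equiv), THF, −78 °C; aq. NH4Cl
Reagents that add atoms: isopropenylmagnesium bromide C=C(C)[Mg]Br
Why: The first equivalent turns the acidic nitro group into an inert nitronate and the organocerium reagent then adds 1,2 to the ketone without enolisation, from the equatorial direction anti to the side chain, so the hydroxyl ends up cis to the side chain.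

Step 4
Reactants: 6 (1R,2R)-2-[(2R)-3-methyl-1-nitrobutan-2-yl]-1-(prop-1-en-2-yl)cyclohexan-1-ol
Product: 7 triethyl{[(1R,2R)-2-[(2R)-3-methyl-1-nitrobutan-2-yl]-1-(prop-1-en-2-yl)cyclohexyl]oxy}silane
Conditions: Et3SiOTf, 2,6-lutidine, CH2Cl2, −78 to 0 °C
Reagents that add atoms: triethylsilyl trifluoromethanesulfonate CC[Si](CC)(CC)OS(=O)(=O)C(F)(F)F
Why: Silylation of the tertiary alcohol prevents lactol formation with the later aldehyde and gives the oxygen that drives the pinacol shift.

Step 5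
Reactants: 7 triethyl{[(1R,2R)-2-[(2R)-3-methyl-1-nitrobutan-2-yl]-1-(prop-1-en-2-yl)cyclohexyl]oxy}silane
Product: 8 (2R)-3-methyl-2-[(1R,2R)-2-(prop-1-en-2-yl)-2-(triethylsilyloxy)cyclohexyl]butanal
Conditions: NaOMe, MeOH, 0 °C; then aq. TiCl3, NH4OAc buffer (pH 5–6), THF, 0 °C to rt
Reagents that add atoms: water O
Why: Nef reaction in which TiCl3 reduces the nitronate to the imine, which hydrolyses near neutral pH, so the alkene, the silyl ether and the stereocentre next to the new aldehyde should survive.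

Step 6
Reactants: 8 (2R)-3-methyl-2-[(1R,2R)-2-(prop-1-en-2-yl)-2-(triethylsilyloxy)cyclohexyl]butanal
Product: 9 3α-hydroxy-4β-isopropyl-1β-methyl-5βH-bicyclo[5.3.0]decan-10-one
Conditions: SnCl4 (1.2 equiv), CH2Cl2, −78 to −40 °C; aq. NaHCO3
Reagents that add atoms: none
Why: SnCl4 activates the aldehyde, the terminal isopropenyl carbon attacks it through a chair transition state with side chain and alkenyl group both equatorial (C2–C3 bond formed, tertiary cation at C1), and the cation is quenched at once by 1,2-migration of ring carbon C5 from the silyloxy carbon C10 to C1, C10 becoming the ketone. The closest known reaction type is the Lewis acid-promoted Prins cyclization/pinacol rearrangement of 1-alkenyl-2-(2-oxoethyl)- or 2-(2,2-dialkoxyethyl)cycloalkanol silyl ethers, which gives cis-fused cyclopentane-annulated cycloalkanones with one-carbon ring enlargement. The five-membered ring is closed by a 6-endo Prins closure (ring C3–C2–C1–C10–C5–C4) followed by ring contraction, and the seven-membered ring arises from the cyclohexane by the same 1,2-shift, so no medium-ring cyclization is needed. C1 is set with its methyl cis to H-5 because C5 migrates with retention across the face of the cation on which it already sits in the trans-fused chair; the C3 oxygen ends up equatorial in that chair (α, cis to H-4), and C4 and C5 are carried over from 8 with the isopropyl group equatorial. The step needs the pinacol shift to outrun proton loss from the cation (ene-type product) and C5 rather than C9 to migrate: the axial silyloxy group holds the C10–C5 bond, not the equatorial C10–C9 bond, in line with the empty orbital, and the electron-rich silyloxy oxygen makes the shift fast. The (1R,2R,2′R) configuration of 8 secures this chair because only the silyloxy group is axial.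

Step 7
Reactants: 9 3α-hydroxy-4β-isopropyl-1β-methyl-5βH-bicyclo[5.3.0]decan-10-one
Product: 10 4-isopropyl-1β-methyl-5βH-bicyclo[5.3.0]dec-3-en-10-one
Conditions: Burgess reagent (2 equiv), toluene, 70 °C
Reagents that add atoms: none
Why: Burgess dehydration is a syn elimination of the sulfamate; the tertiary H-4 is cis to the 3α-oxygen, so the more substituted C3=C4 alkene should form.

Step 8
Reactants: 10 4-isopropyl-1β-methyl-5βH-bicyclo[5.3.0]dec-3-en-10-one
Product: 11 3β,4β-dihydroxy-4α-isopropyl-1β-methyl-5βH-bicyclo[5.3.0]decan-10-one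
Conditions: OsO4 (5 mol %), NMO (1.5 equiv), acetone/H2O, rt
Reagents that add atoms: osmium tetroxide O=[Os](=O)(=O)=O; N-methylmorpholine N-oxide C[N+]1([O-])CCOCC1; water O
Why: Catalytic cis-dihydroxylation on the face anti to the allylic C5–C6 bond and the seven-membered ring (convex β face) should set both hydroxyls β and push the isopropyl group α.

Step 9
Reactants: 11 3β,4β-dihydroxy-4α-isopropyl-1β-methyl-5βH-bicyclo[5.3.0]decan-10-one
Product: 12 3β-acetoxy-4β-hydroxy-4α-isopropyl-1β-methyl-5βH-bicyclo[5.3.0]decan-10-one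
Conditions: Ac2O, pyridine, DMAP (cat.), CH2Cl2, 0 °C to rt
Reagents that add atoms: acetic anhydride CC(=O)OC(C)=O
Why: Only the secondary C3 hydroxyl is acylated; the tertiary C4 hydroxyl is inert under these conditions.

Step 10
Reactants: 12 3β-acetoxy-4β-hydroxy-4α-isopropyl-1β-methyl-5βH-bicyclo[5.3.0]decan-10-one
Product: 13 3β-acetoxy-4β-hydroxy-4α-isopropyl-1β-methyl-5βH-bicyclo[5.3.0]dec-8-en-10-one
Conditions: IBX (2 equiv), DMSO/fluorobenzene, 70 °C
Reagents that add atoms: none
Why: IBX dehydrogenation proceeds through the enol, and only C9 is enolisable because C1 is quaternary, so a single enone is possible.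

Step 11
Reactants: 13 3β-acetoxy-4β-hydroxy-4α-isopropyl-1β-methyl-5βH-bicyclo[5.3.0]dec-8-en-10-one
Product: 14 3β-acetoxy-4β-hydroxy-4α-isopropyl-1β,8β-dimethyl-5βH-bicyclo[5.3.0]decan-10-one
Conditions: MeMgBr (3 equiv), CuI (10 mol %), THF, −40 °C; aq. NH4Cl
Reagents that add atoms: methylmagnesium bromide C[Mg]Br
Why: Copper-catalysed conjugate addition installs the C8 methyl group (β expected from convex-face attack); the C8 configuration does not matter because C8 becomes sp2 in step 12.

Step 12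
Reactants: 14 3β-acetoxy-4β-hydroxy-4α-isopropyl-1β,8β-dimethyl-5βH-bicyclo[5.3.0]decan-10-one
Product: 15 3β-acetoxy-4β-hydroxy-4α-isopropyl-1β,8-dimethyl-5βH-bicyclo[5.3.0]deca-6,8-dien-10-one
Conditions: IBX (4 equiv), DMSO, 80 °C
Reagents that add atoms: none
Why: Two successive IBX dehydrogenations (α,β, then γ,δ through the dienol) should give the linear dienone, since the quaternary C1 blocks the other side of the ketone.

Step 13
Reactants: 15 3β-acetoxy-4β-hydroxy-4α-isopropyl-1β,8-dimethyl-5βH-bicyclo[5.3.0]deca-6,8-dien-10-one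
Product: 17 3β-acetoxy-6α,7α-epoxy-4β-hydroxy-4α-isopropyl-1β,8-dimethyl-5βH-bicyclo[5.3.0]dec-8-en-10-one, via 6β-bromo-7α-hydroxy enone 16 (not isolated)
Conditions: NBS (1.2 equiv), THF/H2O, 0 °C; then K2CO3, MeCN, rt
Reagents that add atoms: water O; N-bromosuccinimide O=C1CCC(=O)N1Br (bromine kept in 16 only)
Why: Bromohydrin formation and closure: the bromonium ion forms at the less deactivated γ,δ-alkene on the open β face, water opens it anti at the allylic C7, and base closes the epoxide with inversion at C6, so the C6–O bond is set α as in the target (a peracid would give the β-epoxide).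

Step 14
Reactants: 17 3β-acetoxy-6α,7α-epoxy-4β-hydroxy-4α-isopropyl-1β,8-dimethyl-5βH-bicyclo[5.3.0]dec-8-en-10-one
Product: 18 3β-acetoxy-4β,6α-dihydroxy-4α-isopropyl-1β,8-dimethyl-5βH-bicyclo[5.3.0]dec-7-en-10-one
Conditions: SmI2 (2.2 equiv), THF/MeOH, −78 °C
Reagents that add atoms: none
Why: SmI2 reduction of a γ,δ-epoxy enone expels the C7–O bond to give a samarium dienolate that is protonated kinetically at C9, leaving the β,γ-unsaturated ketone and the 6α-hydroxyl untouched.

Step 15
Reactants: 19 4-hydroxybenzoic acid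
Product: 21 4-(tert-butyldimethylsilyloxy)benzoic acid, via bis-silyl derivative 20 (not isolated)
Conditions: TBSCl (2.2 equiv), imidazole, DMF, rt; then K2CO3, MeOH/THF/H2O, rt; citric acid
Reagents that add atoms: tert-butyldimethylsilyl chloride CC(C)(C)[Si](C)(C)Cl
Why: Bis-silylation followed by selective hydrolysis of the labile silyl ester leaves only the phenol protected.

Step 16
Reactants: 18 3β-acetoxy-4β,6α-dihydroxy-4α-isopropyl-1β,8-dimethyl-5βH-bicyclo[5.3.0]dec-7-en-10-one; 21 4-(tert-butyldimethylsilyloxy)benzoic acid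
Product: 22 3β-acetoxy-6α-[4-(tert-butyldimethylsilyloxy)benzoyloxy]-4β-hydroxy-4α-isopropyl-1β,8-dimethyl-5βH-bicyclo[5.3.0]dec-7-en-10-one
Conditions: DCC, DMAP (cat.), CH2Cl2, 0 °C
Reagents that add atoms: none
Why: Steglich esterification of the only free secondary hydroxyl proceeds with retention at C6; the low temperature and catalytic DMAP are chosen to avoid conjugation of the β,γ-enone.

Step 17
Reactants: 22 3β-acetoxy-6α-[4-(tert-butyldimethylsilyloxy)benzoyloxy]-4β-hydroxy-4α-isopropyl-1β,8-dimethyl-5βH-bicyclo[5.3.0]dec-7-en-10-one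
Product: 23 3β-acetoxy-6α-[4-(tert-butyldimethylsilyloxy)benzoyloxy]-4α-isopropyl-1β,8-dimethyl-5βH-bicyclo[5.3.0]dec-7-ene-4β,10β-diol
Conditions: SmI2 (2.5 equiv), THF/H2O, 0 °C
Reagents that add atoms: none
Why: Single-electron reduction in which the ketyl-derived organosamarium places its bulky oxygen on the open convex β face and is protonated from the α face should give the thermodynamically favoured 10β-alcohol; hydride reagents are avoided because they are expected to attack from the β face and give the 10α-epimer.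

Step 18
Reactants: 23 3β-acetoxy-6α-[4-(tert-butyldimethylsilyloxy)benzoyloxy]-4α-isopropyl-1β,8-dimethyl-5βH-bicyclo[5.3.0]dec-7-ene-4β,10β-diol
Product: 24 3β-acetoxy-6α-(4-hydroxybenzoyloxy)-4α-isopropyl-1β,8-dimethyl-5βH-bicyclo[5.3.0]dec-7-ene-4β,10β-diol (CNP0146780.2)
Conditions: HF·pyridine, THF/pyridine, 0 °C
Reagents that add atoms: none
Why: Fluoride cleaves the aryl silyl ether far faster than it touches the acetate, the benzoate or the alcohols.

**Compound list**
1 | 2-methylpropanal | CC(C)C=O | starting material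
2 | 3-methyl-1-nitrobutan-2-ol (racemic, not isolated) | CC(C)C(O)C[N+](=O)[O-] | intermediate
3 | (E)-3-methyl-1-nitrobut-1-ene | CC(C)/C=C/[N+](=O)[O-] | intermediate
4 | cyclohexanone | O=C1CCCCC1 | starting material
5 | (2R)-2-[(2R)-3-methyl-1-nitrobutan-2-yl]cyclohexan-1-one | O=C1CCCC[C@@H]1[C@H](C[N+](=O)[O-])C(C)C | intermediate
6 | (1R,2R)-2-[(2R)-3-methyl-1-nitrobutan-2-yl]-1-(prop-1-en-2-yl)cyclohexan-1-ol | C=C(C)[C@@]1(O)CCCC[C@@H]1[C@H](C[N+](=O)[O-])C(C)C | intermediate
7 | triethylsilyl ether of 6 | C=C(C)[C@@]1(O[Si](CC)(CC)CC)CCCC[C@@H]1[C@H](C[N+](=O)[O-])C(C)C | intermediate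
8 | (2R)-3-methyl-2-[(1R,2R)-2-(prop-1-en-2-yl)-2-(triethylsilyloxy)cyclohexyl]butanal | C=C(C)[C@@]1(O[Si](CC)(CC)CC)CCCC[C@@H]1[C@H](C=O)C(C)C | intermediate
9 | 3α-hydroxy-4β-isopropyl-1β-methyl-5βH-bicyclo[5.3.0]decan-10-one | O[C@@H]1C[C@]2(C)C(=O)CCCC[C@@H]2[C@H]1C(C)C | intermediate
10 | 4-isopropyl-1β-methyl-5βH-bicyclo[5.3.0]dec-3-en-10-one | CC(C)C1=CC[C@]2(C)C(=O)CCCC[C@@H]21 | intermediate
11 | 3β,4β-dihydroxy-4α-isopropyl-1β-methyl-5βH-bicyclo[5.3.0]decan-10-one | O[C@H]1C[C@]2(C)C(=O)CCCC[C@@H]2[C@]1(O)C(C)C | intermediate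
12 | 3β-acetoxy-4β-hydroxy-4α-isopropyl-1β-methyl-5βH-bicyclo[5.3.0]decan-10-one | CC(=O)O[C@H]1C[C@]2(C)C(=O)CCCC[C@@H]2[C@]1(O)C(C)C | intermediate
13 | 3β-acetoxy-4β-hydroxy-4α-isopropyl-1β-methyl-5βH-bicyclo[5.3.0]dec-8-en-10-one | CC(=O)O[C@H]1C[C@]2(C)C(=O)C=CCC[C@@H]2[C@]1(O)C(C)C | intermediate
14 | 3β-acetoxy-4β-hydroxy-4α-isopropyl-1β,8β-dimethyl-5βH-bicyclo[5.3.0]decan-10-one (8-epimer converges) | CC(=O)O[C@H]1C[C@]2(C)C(=O)C[C@@H](C)CC[C@@H]2[C@]1(O)C(C)C | intermediate
15 | 3β-acetoxy-4β-hydroxy-4α-isopropyl-1β,8-dimethyl-5βH-bicyclo[5.3.0]deca-6,8-dien-10-one | CC(=O)O[C@H]1C[C@]2(C)C(=O)C=C(C)C=C[C@@H]2[C@]1(O)C(C)C | intermediate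
16 | 3β-acetoxy-6β-bromo-4β,7α-dihydroxy-4α-isopropyl-1β,8-dimethyl-5βH-bicyclo[5.3.0]dec-8-en-10-one (not isolated) | CC(=O)O[C@H]1C[C@]2(C)C(=O)C=C(C)[C@H](O)[C@@H](Br)[C@@H]2[C@]1(O)C(C)C | intermediate
17 | 3β-acetoxy-6α,7α-epoxy-4β-hydroxy-4α-isopropyl-1β,8-dimethyl-5βH-bicyclo[5.3.0]dec-8-en-10-one | CC(=O)O[C@H]1C[C@]2(C)C(=O)C=C(C)[C@@H]3O[C@@H]3[C@@H]2[C@]1(O)C(C)C | intermediate
18 | 3β-acetoxy-4β,6α-dihydroxy-4α-isopropyl-1β,8-dimethyl-5βH-bicyclo[5.3.0]dec-7-en-10-one | CC(=O)O[C@H]1C[C@]2(C)C(=O)CC(C)=C[C@H](O)[C@@H]2[C@]1(O)C(C)C | intermediate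
19 | 4-hydroxybenzoic acid | OC(=O)c1ccc(O)cc1 | starting material
20 | tert-butyldimethylsilyl 4-(tert-butyldimethylsilyloxy)benzoate (not isolated) | CC(C)(C)[Si](C)(C)OC(=O)c1ccc(O[Si](C)(C)C(C)(C)C)cc1 | intermediate
21 | 4-(tert-butyldimethylsilyloxy)benzoic acid | OC(=O)c1ccc(O[Si](C)(C)C(C)(C)C)cc1 | intermediate
22 | 3β-acetoxy-6α-[4-(tert-butyldimethylsilyloxy)benzoyloxy]-4β-hydroxy-4α-isopropyl-1β,8-dimethyl-5βH-bicyclo[5.3.0]dec-7-en-10-one | CC(=O)O[C@H]1C[C@]2(C)C(=O)CC(C)=C[C@H](OC(=O)c3ccc(O[Si](C)(C)C(C)(C)C)cc3)[C@@H]2[C@]1(O)C(C)C | intermediate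
23 | 3β-acetoxy-6α-[4-(tert-butyldimethylsilyloxy)benzoyloxy]-4α-isopropyl-1β,8-dimethyl-5βH-bicyclo[5.3.0]dec-7-ene-4β,10β-diol | CC(=O)O[C@H]1C[C@]2(C)[C@@H](O)CC(C)=C[C@H](OC(=O)c3ccc(O[Si](C)(C)C(C)(C)C)cc3)[C@@H]2[C@]1(O)C(C)C | intermediate
24 | 3β-acetoxy-6α-(4-hydroxybenzoyloxy)-4α-isopropyl-1β,8-dimethyl-5βH-bicyclo[5.3.0]dec-7-ene-4β,10β-diol (CNP0146780.2) | CC(=O)O[C@H]1C[C@]2(C)[C@@H](O)CC(C)=C[C@H](OC(=O)c3ccc(O)cc3)[C@@H]2[C@]1(O)C(C)C | target

**Step count:** 18 steps in total. Longest linear sequence: 17 steps (steps 1 to 14 and 16 to 18, from 2-methylpropanal); step 15 is a one-step side branch.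

**Three steps most likely to fail**

Step 17 (C10 ketone reduction). The process at risk is face control: protonation of the organosamarium from the β face would give the 10α-alcohol, and electron transfer to the aryl or allylic ester could compete. The fallback sets out from 18 and comes back at 24, and it replaces thermodynamic control by hydroxyl-directed hydride delivery from the α face before the ester is put on. Me4NBH(OAc)3 in MeCN/AcOH at −20 °C binds to the 6α-hydroxyl and delivers hydride to C10 from the α face to give 3β-acetoxy-4α-isopropyl-1β,8-dimethyl-5βH-bicyclo[5.3.0]dec-7-ene-4β,6α,10β-triol F1. MnO2 in CH2Cl2 oxidises only the allylic C6 hydroxyl to give the 4β,10β-dihydroxy-dec-7-en-6-one F2, and Et3SiOTf with 2,6-lutidine at −78 °C gives its 10β-triethylsilyl ether F3. NaBH4/CeCl3 in MeOH at −78 °C then adds hydride to C6 from the open β face to give the 6α-alcohol F4, DCC/DMAP with 21 gives the 6α-aroyl ester 10β-silyl ether F5, and HF·pyridine removes both silyl groups to give 24.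

Step 13 (bromohydrin and epoxide closure). The process at risk is regio- and face control in the bromonium opening (attack at C6, or bromination of the α,β-alkene). The fallback sets out from 15 and comes back at 18, and it accepts the β-epoxide and corrects C6 by oxidation and reduction. mCPBA with NaHCO3 in CH2Cl2 gives the 6β,7β-epoxy-dec-8-en-10-one F6, and SmI2 in THF/MeOH at −78 °C gives the 6β-hydroxy-dec-7-en-10-one F7. MnO2 gives the dec-7-ene-6,10-dione F8, and NaBH4/CeCl3 at −78 °C (1 equiv) reduces the conjugated C6 carbonyl from the β face, the C10 ketone next to the quaternary carbon reacting more slowly, to give 18.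

Step 12 (double dehydrogenation). The process at risk is stalling after the first dehydrogenation or over-oxidation at the higher temperature. The fallback sets out from 14 and comes back at 15, and it makes the second double bond by bromination and elimination. IBX (1.5 equiv) at 65 °C gives the 8-methyl-dec-8-en-10-one F9, NBS with a radical initiator in PhCF3 brominates the ring γ-position to give the 7-bromo enone F10 (epimers at C7), and Li2CO3/LiBr in DMF at 100 °C eliminates HBr to give 15.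

**Further compounds**
F1 | step 17 | 3β-acetoxy-4α-isopropyl-1β,8-dimethyl-5βH-bicyclo[5.3.0]dec-7-ene-4β,6α,10β-triol | CC(=O)O[C@H]1C[C@]2(C)[C@@H](O)CC(C)=C[C@H](O)[C@@H]2[C@]1(O)C(C)C
F2 | step 17 | 3β-acetoxy-4β,10β-dihydroxy-4α-isopropyl-1β,8-dimethyl-5βH-bicyclo[5.3.0]dec-7-en-6-one | CC(=O)O[C@H]1C[C@]2(C)[C@@H](O)CC(C)=CC(=O)[C@@H]2[C@]1(O)C(C)C
F3 | step 17 | 3β-acetoxy-4β-hydroxy-4α-isopropyl-1β,8-dimethyl-10β-(triethylsilyloxy)-5βH-bicyclo[5.3.0]dec-7-en-6-one | CC(=O)O[C@H]1C[C@]2(C)[C@@H](O[Si](CC)(CC)CC)CC(C)=CC(=O)[C@@H]2[C@]1(O)C(C)C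
F4 | step 17 | 3β-acetoxy-4α-isopropyl-1β,8-dimethyl-10β-(triethylsilyloxy)-5βH-bicyclo[5.3.0]dec-7-ene-4β,6α-diol | CC(=O)O[C@H]1C[C@]2(C)[C@@H](O[Si](CC)(CC)CC)CC(C)=C[C@H](O)[C@@H]2[C@]1(O)C(C)C
F5 | step 17 | 3β-acetoxy-6α-[4-(tert-butyldimethylsilyloxy)benzoyloxy]-4α-isopropyl-1β,8-dimethyl-10β-(triethylsilyloxy)-5βH-bicyclo[5.3.0]dec-7-en-4β-ol | CC(=O)O[C@H]1C[C@]2(C)[C@@H](O[Si](CC)(CC)CC)CC(C)=C[C@H](OC(=O)c3ccc(O[Si](C)(C)C(C)(C)C)cc3)[C@@H]2[C@]1(O)C(C)C
F6 | step 13 | 3β-acetoxy-6β,7β-epoxy-4β-hydroxy-4α-isopropyl-1β,8-dimethyl-5βH-bicyclo[5.3.0]dec-8-en-10-one | CC(=O)O[C@H]1C[C@]2(C)C(=O)C=C(C)[C@H]3O[C@H]3[C@@H]2[C@]1(O)C(C)C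
F7 | step 13 | 3β-acetoxy-4β,6β-dihydroxy-4α-isopropyl-1β,8-dimethyl-5βH-bicyclo[5.3.0]dec-7-en-10-one | CC(=O)O[C@H]1C[C@]2(C)C(=O)CC(C)=C[C@@H](O)[C@@H]2[C@]1(O)C(C)C
F8 | step 13 | 3β-acetoxy-4β-hydroxy-4α-isopropyl-1β,8-dimethyl-5βH-bicyclo[5.3.0]dec-7-ene-6,10-dione | CC(=O)O[C@H]1C[C@]2(C)C(=O)CC(C)=CC(=O)[C@@H]2[C@]1(O)C(C)C
F9 | step 12 | 3β-acetoxy-4β-hydroxy-4α-isopropyl-1β,8-dimethyl-5βH-bicyclo[5.3.0]dec-8-en-10-one | CC(=O)O[C@H]1C[C@]2(C)C(=O)C=C(C)CC[C@@H]2[C@]1(O)C(C)C
F10 | step 12 | 3β-acetoxy-7-bromo-4β-hydroxy-4α-isopropyl-1β,8-dimethyl-5βH-bicyclo[5.3.0]dec-8-en-10-one (C7 epimers) | CC(=O)O[C@H]1C[C@]2(C)C(=O)C=C(C)C(Br)C[C@@H]2[C@]1(O)C(C)C
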